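**Plan**

- Numbering used below: ring A is the cyclohexane-1,2-diol (C1 = C(OH)CH3, C2 = CHOH, C3 = CH–CH2, C4 = CH–isopropenyl); ring B is the bromocyclohexyl ring (C1 = CH on the alkene, C3 = CHBr, C4 = C(OH)CH3).
- Retrosynthesis cuts (a) the ring A C3–CH2 bond (ketone enolate + allylic iodide) and (b) the ring B C3(Br)–C4(OH)(CH3) bond, which opens ring B to (5R)-7,7-dibromo-5-isopropenylheptan-2-one, i.e. ring-opened (R)-limonene.
- Enabling feature: in ring B the CHBr carbon C3 is bonded to the methyl carbinol C4 (a masked methyl ketone), C1 lies 1,3 to C3 and 1,4 to C4, and O and Br are cis. A CHBr2 chain end, reduced to a CHBr–Sm carbenoid, can therefore add to the methyl ketone end in a chair anchored by C1, and the cis alkoxide cannot close to an epoxide.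
- Forward, ring B: limonene oxide → keto aldehyde → gem-dibromide → samarium carbenoid ring closure → silyl ether → allylic chloride → allylic iodide.
- Forward, ring A and union: (S)-carvone → trans epoxy ketone → hydride opening to the 1,2-diol → α-ketol → silyl ether; enolate allylation joins the halves; ketone reduction and desilylation finish.
- Stereochemistry: ring B C1 is bought with (R)-limonene and relays C3 and C4 in the key event. Ring A C4 is bought with (S)-carvone and relays C1 (epoxidation anti to isopropenyl), C3 (alkylation anti to isopropenyl) and C2 (axial hydride delivery).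

Key step: step 3

Assumption: commercial (+)-limonene oxide is the (4R) cis/trans mixture; both epoxide isomers converge on 3 in step 1.

**Route**

Step 1
Reactants: 1 (4R)-limonene 1,2-oxide (cis/trans mixture)
Product: 3 (3R)-6-oxo-3-(prop-1-en-2-yl)heptanal, via limonene-1,2-diol 2 (not isolated)
Conditions: HIO4·2H2O (1.1 equiv), THF/H2O, 0 °C to rt
Reagents that add atoms: water, O
Why: Periodic acid first hydrolyses the epoxide to the trans-diaxial glycol (both epoxide isomers converge) and then cleaves it (Malaprade glycol cleavage) to the keto aldehyde, leaving the isopropenyl group and the stereocentre untouched.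

Step 2
Reactants: 3 (3R)-6-oxo-3-(prop-1-en-2-yl)heptanal
Product: 4 (5R)-7,7-dibromo-5-(prop-1-en-2-yl)heptan-2-one
Conditions: P(OPh)3 (1.2 equiv), Br2 (1.1 equiv), Et3N (1.3 equiv), CH2Cl2, –78 °C
Reagents that add atoms: bromine, BrBr
Why: Deoxygenative gem-dibromination of an aldehyde with the triphenyl phosphite–bromine reagent runs through an α-bromoalkoxyphosphonium salt already at –78 °C, where the enolisable methyl ketone is much slower and no free bromine is left for the alkene; no stereocentre is touched.

Step 3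
Reactants: 4 (5R)-7,7-dibromo-5-(prop-1-en-2-yl)heptan-2-one
Product: 7 (1S,2R,4R)-2-bromo-1-methyl-4-(prop-1-en-2-yl)cyclohexan-1-ol, via α-bromoalkylsamarium carbenoid 5 (not isolated), via samarium alkoxide 6 (not isolated)
Conditions: 4 added slowly to SmI2 (2.5 equiv), THF, –78 to –20 °C; then pH 7 phosphate buffer
Reagents that add atoms: none
Why: Proposed new method: two single-electron transfers from divalent samarium turn one C–Br bond of the gem-dibromide into a carbon–samarium bond, and the resulting α-bromoalkyl carbenoid 5 (trivalent samarium) adds to the tethered methyl ketone to give the bromohydrin alkoxide 6, which is protonated on work-up. The closest known reaction types are the halomethylation of ketones with a dihalomethane and SmI2 (intermolecular samarium carbenoid addition) and the intramolecular samarium Barbier cyclisation of ω-halo ketones; using a secondary α-bromo carbenoid for ring closure is the new element. The six-membered ring closes in the 6-exo-trig mode (carbanionic C7 onto the C2 carbonyl of 4) through a chair with the isopropenyl group equatorial. The carbinol centre (1S) is set by the ketone methyl taking the equatorial site so that the samarium-bound oxygen is axial, and the bromine centre (2R) by bromine taking the equatorial site gauche to that oxygen, where samarium can bridge O and Br; the carbenoid epimers are expected to interconvert (bromine–samarium exchange with unreacted 4), so the outcome is decided in the addition. The step needs reduction of the gem-dibromide in preference to the ketone and to the secondary C–Br bond of the product, which HMPA-free SmI2 at low temperature should provide, and addition faster than α-elimination, which the six-membered transition state favours. Only the cis (1S,2R) alkoxide lacks an anti-periplanar O/Br pair and survives, whereas a trans epimer would close to limonene oxide 1 and could be returned to step 1.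

Step 4
Reactants: 7 (1S,2R,4R)-2-bromo-1-methyl-4-(prop-1-en-2-yl)cyclohexan-1-ol
Product: 8 {[(1S,2R,4R)-2-bromo-1-methyl-4-(prop-1-en-2-yl)cyclohexyl]oxy}triethylsilane
Conditions: TESOTf (1.5 equiv), 2,6-lutidine (2.5 equiv), CH2Cl2, –78 to 0 °C
Reagents that add atoms: triethylsilyl trifluoromethanesulfonate (TESOTf), CC[Si](CC)(CC)OS(=O)(=O)C(F)(F)F
Why: Silyl triflate silylation of a hindered tertiary alcohol with a non-nucleophilic base; the cis-bromohydrin cannot close to an epoxide and no stereocentre changes.

Step 5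
Reactants: 8 {[(1S,2R,4R)-2-bromo-1-methyl-4-(prop-1-en-2-yl)cyclohexyl]oxy}triethylsilane
Product: 9 {[(1S,2R,4R)-2-bromo-4-(3-chloroprop-1-en-2-yl)-1-methylcyclohexyl]oxy}triethylsilane
Conditions: Ca(OCl)2, solid CO2, CH2Cl2/H2O, 0 °C
Reagents that add atoms: calcium hypochlorite, Ca(OCl)2, [Ca+2].[O-]Cl.[O-]Cl
Why: Ene-type allylic chlorination of the 1,1-disubstituted alkene by HOCl (from Ca(OCl)2 and CO2) puts chlorine on the terminal carbon and shifts the double bond toward the methyl group, as known for isopropenyl groups of carvone-type terpenes; the ring stereocentres are not involved.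

Step 6
Reactants: 9 {[(1S,2R,4R)-2-bromo-4-(3-chloroprop-1-en-2-yl)-1-methylcyclohexyl]oxy}triethylsilane
Product: 10 {[(1S,2R,4R)-2-bromo-4-(3-iodoprop-1-en-2-yl)-1-methylcyclohexyl]oxy}triethylsilane
Conditions: NaI (3 equiv), acetone, rt, dark; used directly
Reagents that add atoms: sodium iodide (NaI), [Na+].[I-]
Why: Finkelstein halide exchange (SN2) at the allylic chloride, driven by precipitation of NaCl, gives the more reactive allylic iodide, while the hindered secondary ring bromide is inert.

Step 7
Reactants: 11 (S)-carvone, (5S)-2-methyl-5-(prop-1-en-2-yl)cyclohex-2-en-1-one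
Product: 12 (1S,4S,6S)-1-methyl-4-(prop-1-en-2-yl)-7-oxabicyclo[4.1.0]heptan-2-one
Conditions: 30% H2O2, aq. NaOH (cat.), MeOH, 0 °C
Reagents that add atoms: hydrogen peroxide, OO
Why: Weitz–Scheffer nucleophilic epoxidation of the enone: hydroperoxide adds axially to the β-carbon anti to the isopropenyl group, so the epoxide oxygen ends trans to isopropenyl (1S,6S), and the isolated alkene is not attacked.

Step 8
Reactants: 12 (1S,4S,6S)-1-methyl-4-(prop-1-en-2-yl)-7-oxabicyclo[4.1.0]heptan-2-one
Product: 14 (1S,2R,4S)-1-methyl-4-(prop-1-en-2-yl)cyclohexane-1,2-diol, via lithium epoxy alkoxide 13 (not isolated)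
Conditions: LiEt3BH (3 equiv), THF, –78 °C, then rt to 40 °C; then H2O
Reagents that add atoms: none
Why: Lithium triethylborohydride first reduces the ketone anti to the epoxide oxygen (cis-epoxy alkoxide 13, which cannot undergo Payne migration) and then opens the trisubstituted epoxide by SN2 hydride attack at the secondary carbon (hydride reduction of an epoxide at the less substituted carbon), so the tertiary C1–O bond and its configuration are retained; the C2 configuration is erased in step 9, so any C2 epimer converges.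

Step 9
Reactants: 14 (1S,2R,4S)-1-methyl-4-(prop-1-en-2-yl)cyclohexane-1,2-diol
Product: 15 (2S,5S)-2-hydroxy-2-methyl-5-(prop-1-en-2-yl)cyclohexan-1-one
Conditions: IBX (1.5 equiv), DMSO, rt
Reagents that add atoms: none
Why: IBX oxidation converts the secondary alcohol of a 1,2-diol into the α-ketol without glycol cleavage and leaves the tertiary alcohol, its configuration and the alkene alone.

Step 10
Reactants: 15 (2S,5S)-2-hydroxy-2-methyl-5-(prop-1-en-2-yl)cyclohexan-1-one
Product: 16 (2S,5S)-2-methyl-5-(prop-1-en-2-yl)-2-[(triethylsilyl)oxy]cyclohexan-1-one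
Conditions: TESOTf (1.3 equiv), 2,6-lutidine (2 equiv), CH2Cl2, –78 °C
Reagents that add atoms: triethylsilyl trifluoromethanesulfonate (TESOTf), CC[Si](CC)(CC)OS(=O)(=O)C(F)(F)F
Why: Silyl triflate silylation of the tertiary alcohol at –78 °C is much faster than silyl enol ether formation with the weak base 2,6-lutidine and removes the acidic proton before enolate chemistry.

Step 11
Reactants: 16 (2S,5S)-2-methyl-5-(prop-1-en-2-yl)-2-[(triethylsilyl)oxy]cyclohexan-1-one; 10 {[(1S,2R,4R)-2-bromo-4-(3-iodoprop-1-en-2-yl)-1-methylcyclohexyl]oxy}triethylsilane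
Product: 18 (2S,5S,6R)-6-{2-[(1R,3R,4S)-3-bromo-4-methyl-4-[(triethylsilyl)oxy]cyclohexyl]prop-2-en-1-yl}-2-methyl-5-(prop-1-en-2-yl)-2-[(triethylsilyl)oxy]cyclohexan-1-one, via lithium enolate 17 (not isolated)
Conditions: LiN(i-Pr)2 (1.05 equiv), THF, –78 °C; then 10, DMPU, –78 to –20 °C
Reagents that add atoms: none
Why: Kinetic lithium enolate formation can occur only toward C6 because C2 is quaternary, and SN2 C-alkylation by the allylic iodide takes place anti to the adjacent C5 isopropenyl group (trans-2,3 outcome as in alkylations of carvone and 3-substituted cyclohexanone enolates) to set C6 as R, the diequatorial isomer also being the thermodynamic one; the secondary bromide and the silyl ethers are inert.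

Step 12
Reactants: 18 (the coupled ketone)
Product: 19 (1S,2S,5S,6R)-6-{2-[(1R,3R,4S)-3-bromo-4-methyl-4-[(triethylsilyl)oxy]cyclohexyl]prop-2-en-1-yl}-2-methyl-5-(prop-1-en-2-yl)-2-[(triethylsilyl)oxy]cyclohexan-1-ol
Conditions: NaBH4, MeOH/THF, 0 °C
Reagents that add atoms: none
Why: Borohydride reduction of the cyclohexanone by axial attack from the face opposite the axial C2 methyl group should give the equatorial alcohol (1S), trans to both the C2 silyloxy group and the C6 side chain, and NaBH4 touches neither the secondary bromide nor the alkenes.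

Step 13
Reactants: 19 (the bis-silyl ether alcohol)
Product: 20 (1S,2S,3R,4S)-3-{2-[(1R,3R,4S)-3-bromo-4-hydroxy-4-methylcyclohexyl]prop-2-en-1-yl}-1-methyl-4-(prop-1-en-2-yl)cyclohexane-1,2-diol
Conditions: HF·pyridine, pyridine/THF, 0 °C to rt
Reagents that add atoms: none
Why: Fluoride-mediated desilylation cleaves both tertiary triethylsilyl ethers under buffered conditions that neither ionise the tertiary alcohols nor eliminate the secondary bromide (the cis-bromohydrin cannot form an epoxide).

**Compound list**

1 | (4R)-1-methyl-4-(prop-1-en-2-yl)-7-oxabicyclo[4.1.0]heptane, (+)-limonene oxide, cis/trans mixture | CC(=C)[C@@H]1CCC2(C)OC2C1 | starting material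
2 | (1S,2S,4R)-1-methyl-4-(prop-1-en-2-yl)cyclohexane-1,2-diol (trans-diaxial limonene-1,2-diol) | CC(=C)[C@@H]1CC[C@](C)(O)[C@@H](O)C1 | intermediate
3 | (3R)-6-oxo-3-(prop-1-en-2-yl)heptanal | CC(=O)CC[C@H](CC=O)C(C)=C | intermediate
4 | (5R)-7,7-dibromo-5-(prop-1-en-2-yl)heptan-2-one | CC(=O)CC[C@H](CC(Br)Br)C(C)=C | intermediate
5 | [(3R)-1-bromo-6-oxo-3-(prop-1-en-2-yl)heptyl]samarium diiodide (carbenoid, trivalent samarium, epimers at C1) | CC(=O)CC[C@H](CC(Br)[Sm](I)I)C(C)=C | intermediate
6 | {[(1S,2R,4R)-2-bromo-1-methyl-4-(prop-1-en-2-yl)cyclohexyl]oxy}samarium diiodide | CC(=C)[C@@H]1CC[C@](C)(O[Sm](I)I)[C@H](Br)C1 | intermediate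
7 | (1S,2R,4R)-2-bromo-1-methyl-4-(prop-1-en-2-yl)cyclohexan-1-ol (OH axial, Br equatorial, cis) | CC(=C)[C@@H]1CC[C@](C)(O)[C@H](Br)C1 | intermediate
8 | {[(1S,2R,4R)-2-bromo-1-methyl-4-(prop-1-en-2-yl)cyclohexyl]oxy}triethylsilane | CC(=C)[C@@H]1CC[C@](C)(O[Si](CC)(CC)CC)[C@H](Br)C1 | intermediate
9 | {[(1S,2R,4R)-2-bromo-4-(3-chloroprop-1-en-2-yl)-1-methylcyclohexyl]oxy}triethylsilane | ClCC(=C)[C@@H]1CC[C@](C)(O[Si](CC)(CC)CC)[C@H](Br)C1 | intermediate
10 | {[(1S,2R,4R)-2-bromo-4-(3-iodoprop-1-en-2-yl)-1-methylcyclohexyl]oxy}triethylsilane | ICC(=C)[C@@H]1CC[C@](C)(O[Si](CC)(CC)CC)[C@H](Br)C1 | intermediate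
11 | (S)-carvone, (5S)-2-methyl-5-(prop-1-en-2-yl)cyclohex-2-en-1-one | CC1=CC[C@@H](CC1=O)C(C)=C | starting material
12 | (1S,4S,6S)-1-methyl-4-(prop-1-en-2-yl)-7-oxabicyclo[4.1.0]heptan-2-one (epoxide trans to isopropenyl) | CC(=C)[C@H]1C[C@@H]2O[C@]2(C)C(=O)C1 | intermediate
13 | lithium alkoxide of the cis-epoxy alcohol from 12 (O–Li cis to the epoxide oxygen) | CC(=C)[C@H]1C[C@@H]2O[C@]2(C)[C@H](O[Li])C1 | intermediate
14 | (1S,2R,4S)-1-methyl-4-(prop-1-en-2-yl)cyclohexane-1,2-diol (tertiary OH trans to isopropenyl) | CC(=C)[C@H]1CC[C@](C)(O)[C@H](O)C1 | intermediate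
15 | (2S,5S)-2-hydroxy-2-methyl-5-(prop-1-en-2-yl)cyclohexan-1-one | CC(=C)[C@H]1CC[C@](C)(O)C(=O)C1 | intermediate
16 | (2S,5S)-2-methyl-5-(prop-1-en-2-yl)-2-[(triethylsilyl)oxy]cyclohexan-1-one | CC(=C)[C@H]1CC[C@](C)(O[Si](CC)(CC)CC)C(=O)C1 | intermediate
17 | lithium enolate of 16 (C1=C6 enolate) | CC(=C)[C@H]1CC[C@](C)(O[Si](CC)(CC)CC)C(O[Li])=C1 | intermediate
18 | (2S,5S,6R)-6-{2-[(1R,3R,4S)-3-bromo-4-methyl-4-[(triethylsilyl)oxy]cyclohexyl]prop-2-en-1-yl}-2-methyl-5-(prop-1-en-2-yl)-2-[(triethylsilyl)oxy]cyclohexan-1-one | C=C(C[C@@H]1[C@@H](C(=C)C)CC[C@](C)(O[Si](CC)(CC)CC)C1=O)[C@@H]1CC[C@](C)(O[Si](CC)(CC)CC)[C@H](Br)C1 | intermediate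
19 | (1S,2S,5S,6R)-6-{2-[(1R,3R,4S)-3-bromo-4-methyl-4-[(triethylsilyl)oxy]cyclohexyl]prop-2-en-1-yl}-2-methyl-5-(prop-1-en-2-yl)-2-[(triethylsilyl)oxy]cyclohexan-1-ol | C=C(C[C@@H]1[C@@H](C(=C)C)CC[C@](C)(O[Si](CC)(CC)CC)[C@H]1O)[C@@H]1CC[C@](C)(O[Si](CC)(CC)CC)[C@H](Br)C1 | intermediate
20 | (1S,2S,3R,4S)-3-{2-[(1R,3R,4S)-3-bromo-4-hydroxy-4-methylcyclohexyl]prop-2-en-1-yl}-1-methyl-4-(prop-1-en-2-yl)cyclohexane-1,2-diol | C=C(C[C@@H]1[C@@H](C(=C)C)CC[C@](C)(O)[C@H]1O)[C@@H]1CC[C@](C)(O)[C@H](Br)C1 | target

**Step count**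

Total: 13 steps. Longest linear sequence: 9 steps (steps 1–6, then 11–13); the ring A branch (steps 7–10) joins at step 11.

**Steps most likely to fail, with fallbacks**

Step 3 (proposed new method). The carbenoid may lose bromide by α-elimination, be protonated or reduced further before it adds, or the bromine-bearing centre may form without facial control if the carbenoid epimers do not equilibrate. The fallback uses only known chemistry and forms no C–C bond; it sets out from 1 and returns at 8. Hydrolysis of 1 (1% aq. H2SO4, THF, 0 °C) gives the trans-diaxial diol 2, isolated this time. Its axial secondary hydroxyl is mesylated (MsCl, pyridine, CH2Cl2, 0 °C) to (1S,2S,5R)-2-hydroxy-2-methyl-5-(prop-1-en-2-yl)cyclohexyl methanesulfonate F1. The tertiary hydroxyl is then silylated (TESOTf, 2,6-lutidine, CH2Cl2, –78 °C) to (1S,2S,5R)-2-methyl-5-(prop-1-en-2-yl)-2-[(triethylsilyl)oxy]cyclohexyl methanesulfonate F2, which blocks epoxide closure. SN2 displacement of the axial mesylate by bromide with inversion (LiBr, DMF, 60 °C) should give 8.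

Step 2. The methyl ketone may compete with the aldehyde for the phosphonium reagent (vinyl bromide formation), or residual bromine may add to the alkene. The fallback replaces kinetic chemoselectivity by protecting-group differentiation; it sets out from 3 and returns at 4. Both carbonyls are acetalised (ethylene glycol, PPTS, benzene, reflux) to 2-methyl-2-[(3R)-4-(1,3-dioxolan-2-yl)-3-(prop-1-en-2-yl)butyl]-1,3-dioxolane F3. The aldehyde acetal alone is unmasked with TESOTf/2,4,6-collidine followed by water (chemoselective cleavage of aldehyde acetals in the presence of ketals) to give (3R)-5-(2-methyl-1,3-dioxolan-2-yl)-3-(prop-1-en-2-yl)pentanal F4. Gem-dibromination (P(OPh)3, Br2, Et3N, CH2Cl2, –78 °C) then gives 2-[(3R)-5,5-dibromo-3-(prop-1-en-2-yl)pentyl]-2-methyl-1,3-dioxolane F5, and mild acid hydrolysis (PPTS, acetone/H2O) gives 4.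

Step 11. Proton transfer between enolate and product, slow SN2 at the branched allylic iodide, or poor facial selectivity may erode the coupling. The fallback changes the mechanism to π-allyl chemistry; it sets out from 16 and 9 and returns at 18. The enolate 17 is transmetalated with ZnCl2 and allylated with the allylic chloride 9 under Pd(PPh3)4 catalysis (zerovalent palladium, Tsuji–Trost-type allylation of a ketone enolate) in THF at 0 °C. Any minor C6 epimer can be equilibrated to the diequatorial isomer with DBU. No new compound is made (none, F0).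

Further compounds
F1 | step 3 | (1S,2S,5R)-2-hydroxy-2-methyl-5-(prop-1-en-2-yl)cyclohexyl methanesulfonate | CC(=C)[C@@H]1CC[C@](C)(O)[C@@H](OS(C)(=O)=O)C1
F2 | step 3 | (1S,2S,5R)-2-methyl-5-(prop-1-en-2-yl)-2-[(triethylsilyl)oxy]cyclohexyl methanesulfonate | CC(=C)[C@@H]1CC[C@](C)(O[Si](CC)(CC)CC)[C@@H](OS(C)(=O)=O)C1
F3 | step 2 | 2-methyl-2-[(3R)-4-(1,3-dioxolan-2-yl)-3-(prop-1-en-2-yl)butyl]-1,3-dioxolane | CC1(CC[C@H](CC2OCCO2)C(C)=C)OCCO1
F4 | step 2 | (3R)-5-(2-methyl-1,3-dioxolan-2-yl)-3-(prop-1-en-2-yl)pentanal | CC1(CC[C@H](CC=O)C(C)=C)OCCO1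
F5 | step 2 | 2-[(3R)-5,5-dibromo-3-(prop-1-en-2-yl)pentyl]-2-methyl-1,3-dioxolane | CC1(CC[C@H](CC(Br)Br)C(C)=C)OCCO1
F0 | step 11 | none | none
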